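Ring B (O–C5–C6=C7–C8) of the hexahydrobenzofuran core is disconnected at C7, the one-carbon CH bridge between C6, whose ring neighbours C1 and C5 are both fully substituted, and the oxygen-bearing allylic C8. In a single operation the C6 ketone of a C5 allyl ether is converted into an alkylidene carbene at C7, which inserts into a C8–H bond: C6=C7 and C7–C8 are formed, ring B closes and C8 is set. The precursor is a (2R,4R)-2-allyloxy-4-silyloxy-2,6,6-trimethylcyclohexanone that carries C8–C11 on O5 and is assembled from ketoisophorone and prenol; the C12–C8′ polyene is added afterwards by Wittig olefination at C11.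

Key step: step 12

Remarks before the steps
- Numbering: carotenoid numbering is used for the core (ring A C1–C6, ring B O–C5–C6=C7–C8, chain C9–C11 and C12–C8′); cyclohexanone numbering is used in the names of the early intermediates.
- Stereochemistry: in the target the C3 hydroxyl is cis to the C5 ether oxygen and C9 is trans to the C5 methyl across ring B, i.e. (3R,5R,8R). This calls for the 4S alcohol of 4-hydroxy-2,2,6-trimethylcyclohexanone.
- Assumption: 2,7-dimethylocta-2,4,6-trienedial (24) and ethyl (2E)-4-(diethoxyphosphoryl)-2-methylbut-2-enoate (25) are taken as purchasable reagents.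
- Precursor design: O3 carries the bulky tert-butyldiphenylsilyl group (least prone to O3→O5 migration under base) and O11 a tert-butyldimethylsilyl group. Both are removed together directly after ring closure, so no deprotection is needed on the polyene.

Step 1
Reactants: 1 ketoisophorone (2,6,6-trimethylcyclohex-2-ene-1,4-dione)
Product: 2 (6R)-2,2,6-trimethylcyclohexane-1,4-dione
Conditions: baker's yeast (Saccharomyces cerevisiae), sucrose, H2O, 30 °C
Reagents that add atoms: none
Why: Enzymatic conjugate reduction of the enedione C=C by the ene-reductase of fermenting yeast delivers hydrogen to one face and should set the methyl-bearing carbon as R.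

Step 2
Reactants: 2 (6R)-2,2,6-trimethylcyclohexane-1,4-dione
Product: 3 (4R,6R)-4-hydroxy-2,2,6-trimethylcyclohexan-1-one
Conditions: LiBH(s-Bu)3, THF, −78 °C; then H2O
Reagents that add atoms: none
Why: Bulky-hydride reduction of the unhindered C4 carbonyl (the C1 carbonyl is shielded by its two substituted α-carbons) proceeds by equatorial attack, away from the axial C2 methyl, and should give the axial alcohol trans to the C6 methyl (4R).

Step 3
Reactants: 3 (4R,6R)-4-hydroxy-2,2,6-trimethylcyclohexan-1-one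
Product: 4 (1S,5R)-3,3,5-trimethyl-4-oxocyclohexyl 4-nitrobenzoate
Conditions: 4-O2NC6H4CO2H, PPh3, i-PrO2CN=NCO2i-Pr, THF, 0 °C → rt
Reagents that add atoms: 4-nitrobenzoic acid, OC(=O)c1ccc(cc1)[N+](=O)[O-]
Why: Mitsunobu esterification displaces the axial oxyphosphonium group by SN2 from the open side of the ring and inverts the carbinol centre to S.

Step 4
Reactants: 4 (1S,5R)-3,3,5-trimethyl-4-oxocyclohexyl 4-nitrobenzoate
Product: 5 (1S)-4-[(tert-butyldimethylsilyl)oxy]-3,5,5-trimethylcyclohex-3-en-1-yl 4-nitrobenzoate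
Conditions: t-BuMe2SiOTf, Et3N, CH2Cl2, 0 °C → rt
Reagents that add atoms: tert-butyldimethylsilyl trifluoromethanesulfonate, CC(C)(C)[Si](C)(C)OS(=O)(=O)C(F)(F)F
Why: Soft enolisation with O-silylation of the ketone, whose only α-hydrogen is on the methyl-bearing carbon, should give the single possible tetrasubstituted silyl enol ether and leave the ester untouched.

Step 5
Reactants: 5 (1S)-4-[(tert-butyldimethylsilyl)oxy]-3,5,5-trimethylcyclohex-3-en-1-yl 4-nitrobenzoate
Product: 6 (1S)-4-[(tert-butyldimethylsilyl)oxy]-3,5,5-trimethylcyclohex-3-en-1-ol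
Conditions: K2CO3, MeOH, 0 °C
Reagents that add atoms: none
Why: Transesterification of the activated 4-nitrobenzoate with methanol frees the homoallylic alcohol, while the hindered tert-butyldimethylsilyl enol ether should resist mild methanolysis.

Step 6
Reactants: 6 (1S)-4-[(tert-butyldimethylsilyl)oxy]-3,5,5-trimethylcyclohex-3-en-1-ol
Product: 9 (2R,4R)-2,4-dihydroxy-2,6,6-trimethylcyclohexan-1-one, via silyloxy epoxide 7 (not isolated), via α-silyloxy ketone 8 (not isolated)
Conditions: m-CPBA, NaHCO3, CH2Cl2, −20 °C → 0 °C; then n-Bu4NF, THF, 0 °C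
Reagents that add atoms: m-chloroperbenzoic acid, O=C(OO)c1cccc(Cl)c1
Why: In this Rubottom oxidation the peracid is guided by hydrogen bonding to the free homoallylic hydroxyl (Henbest effect) while, in the half-chair with that hydroxyl equatorial, the pseudoaxial methyl of the gem-dimethyl carbon screens the opposite face, so that the epoxide, the silyl-shifted ketone and finally the fluoride-released tertiary alcohol should carry the new oxygen cis to the secondary hydroxyl (new centre R).

Step 7
Reactants: 9 (2R,4R)-2,4-dihydroxy-2,6,6-trimethylcyclohexan-1-one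
Product: 10 (2R,4R)-4-[(tert-butyldiphenylsilyl)oxy]-2-hydroxy-2,6,6-trimethylcyclohexan-1-one
Conditions: t-BuPh2SiCl, imidazole, DMF, rt
Reagents that add atoms: tert-butyl(chloro)diphenylsilane, CC(C)(C)[Si](Cl)(c1ccccc1)c1ccccc1
Why: Silylation should discriminate the secondary from the tertiary hydroxyl on steric grounds and install the migration-resistant silyl group needed for the basic step that follows.

Step 8
Reactants: 11 prenol (3-methylbut-2-en-1-ol)
Product: 12 tert-butyldimethyl[(3-methylbut-2-en-1-yl)oxy]silane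
Conditions: t-BuMe2SiCl, imidazole, CH2Cl2, rt
Reagents that add atoms: tert-butyl(chloro)dimethylsilane, CC(C)(C)[Si](C)(C)Cl
Why: Routine silylation of a primary alcohol.

Step 9
Reactants: 12 tert-butyldimethyl[(3-methylbut-2-en-1-yl)oxy]silane
Product: 13 (2E)-4-[(tert-butyldimethylsilyl)oxy]-2-methylbut-2-en-1-ol
Conditions: SeO2 (cat.), t-BuOOH, CH2Cl2, 0 °C → rt
Reagents that add atoms: selenium dioxide, O=[Se]=O (oxygen donor; reoxidised by tert-butyl hydroperoxide, CC(C)(C)OO)
Why: Riley allylic oxidation (ene reaction followed by a [2,3]-shift) of a trisubstituted alkene hydroxylates the methyl group trans to the chain and should give the E allylic alcohol.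

Step 10
Reactants: 13 (2E)-4-[(tert-butyldimethylsilyl)oxy]-2-methylbut-2-en-1-ol
Product: 14 {[(2E)-4-bromo-3-methylbut-2-en-1-yl]oxy}(tert-butyl)dimethylsilane
Conditions: CBr4, PPh3, CH2Cl2, 0 °C
Reagents that add atoms: tetrabromomethane, BrC(Br)(Br)Br
Why: Appel bromination converts the primary allylic alcohol into the bromide by SN2 under neutral conditions without touching the double-bond geometry or the silyl ether.

Step 11
Reactants: 10 (2R,4R)-4-[(tert-butyldiphenylsilyl)oxy]-2-hydroxy-2,6,6-trimethylcyclohexan-1-one; 14 {[(2E)-4-bromo-3-methylbut-2-en-1-yl]oxy}(tert-butyl)dimethylsilane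
Product: 16 (2R,4R)-2-{[(2E)-4-[(tert-butyldimethylsilyl)oxy]-2-methylbut-2-en-1-yl]oxy}-4-[(tert-butyldiphenylsilyl)oxy]-2,6,6-trimethylcyclohexan-1-one, via potassium alkoxide 15 (not isolated)
Conditions: KH, THF, 0 °C; then 14, n-Bu4NI (cat.), 0 °C → rt
Reagents that add atoms: none
Why: In this Williamson etherification the tertiary alkoxide, whose ketone cannot enolise because both α-carbons are fully substituted, should displace the reactive primary allylic bromide by SN2 with both stereocentres and the E geometry unchanged.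

Step 12
Reactants: 16 (2R,4R)-2-{[(2E)-4-[(tert-butyldimethylsilyl)oxy]-2-methylbut-2-en-1-yl]oxy}-4-[(tert-butyldiphenylsilyl)oxy]-2,6,6-trimethylcyclohexan-1-one; 17 trimethylsilyldiazomethane
Product: 21 tert-butyl({(2E)-3-[(2R,6R,7aR)-6-[(tert-butyldiphenylsilyl)oxy]-4,4,7a-trimethyl-2,4,5,6,7,7a-hexahydro-1-benzofuran-2-yl]but-2-en-1-yl}oxy)dimethylsilane [(3R,5R,8R) in carotenoid numbering], via lithiated trimethylsilyldiazomethane 18 (not isolated), via diazoalkene 19 (not isolated), via alkylidene carbene 20 (not isolated)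
Conditions: 17, n-BuLi, THF, −78 °C; then 16, −78 °C → rt
Reagents that add atoms: trimethylsilyldiazomethane (17), C[Si](C)(C)C=[N+]=[N-]
Why: Lithiated trimethylsilyldiazomethane 18 adds to the C6 carbonyl (lithium bridged to the C5 ether oxygen), Peterson-type loss of Me3SiOLi gives diazoalkene 19, loss of N2 gives the singlet alkylidene carbene 20, and its vacant in-plane orbital at C7 inserts concertedly into a C8–H bond. The closest known reaction is the conversion of α-alkoxy ketones into 2,5-dihydrofurans with this reagent (Colvin-type carbene generation followed by 1,5 C–H insertion). Ring B is closed by that 1,5 C–H insertion through a five-membered, nearly planar transition state (C7–C6–C5–O–C8), which makes the C7–C8 bond after C6=C7 has been installed. C8 is the only new stereocentre and is decided by which of its two diastereotopic hydrogens is attacked: in the favoured transition state the C9 alkenyl group lies on the ring B face next to C4H2, which is tied back into ring A, and away from the pseudoaxial C5 methyl, which should give 8R with C9 trans to that methyl. Site selectivity is secured by the substrate: only the C8 hydrogens, activated by the ether oxygen and the C9=C10 bond, are five atoms from C7 in a reachable geometry (insertion at C3–H would need a bridgehead alkene), C6 has two fully substituted neighbours so neither enolisation nor a 1,2-shift can intervene, and the silyl ethers are inert.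

Step 13
Reactants: 21 tert-butyl({(2E)-3-[(2R,6R,7aR)-6-[(tert-butyldiphenylsilyl)oxy]-4,4,7a-trimethyl-2,4,5,6,7,7a-hexahydro-1-benzofuran-2-yl]but-2-en-1-yl}oxy)dimethylsilane
Product: 22 (2R,6R,7aR)-2-[(2E)-4-hydroxybut-2-en-2-yl]-4,4,7a-trimethyl-2,4,5,6,7,7a-hexahydro-1-benzofuran-6-ol
Conditions: n-Bu4NF, THF, 0 °C → rt
Reagents that add atoms: none
Why: Fluoride-induced desilylation should remove both silyl ethers in one operation at the robust C15 stage under non-acidic conditions that leave the doubly allylic C8–O bond alone.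

Step 14
Reactants: 22 (2R,6R,7aR)-2-[(2E)-4-hydroxybut-2-en-2-yl]-4,4,7a-trimethyl-2,4,5,6,7,7a-hexahydro-1-benzofuran-6-ol
Product: 23 (2E)-3-[(2R,6R,7aR)-6-hydroxy-4,4,7a-trimethyl-2,4,5,6,7,7a-hexahydro-1-benzofuran-2-yl]but-2-enal
Conditions: MnO2, CH2Cl2, rt
Reagents that add atoms: none
Why: Activated MnO2 oxidises only the primary allylic alcohol, so the saturated secondary C3 hydroxyl and the dihydrofuran should survive these neutral conditions.

Step 15
Reactants: 24 (2E,4E,6E)-2,7-dimethylocta-2,4,6-trienedial; 25 ethyl (2E)-4-(diethoxyphosphoryl)-2-methylbut-2-enoate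
Product: 27 ethyl (2E,4E,6E,8E,10E)-2,6,11-trimethyl-12-oxododeca-2,4,6,8,10-pentaenoate, via sodium phosphonate carbanion 26 (not isolated)
Conditions: 25, NaH, THF, 0 °C; then added to 24 (2 equiv), THF, −20 °C → 0 °C
Reagents that add atoms: none
Why: Horner–Wadsworth–Emmons olefination with the vinylogous phosphonate should form the new double bond E, and the excess of dialdehyde together with the lower electrophilicity of the extended product aldehyde should hold the reaction at mono-olefination.

Step 16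
Reactants: 27 ethyl (2E,4E,6E,8E,10E)-2,6,11-trimethyl-12-oxododeca-2,4,6,8,10-pentaenoate
Product: 28 ethyl (2E,4E,6E,8E,10E)-12-hydroxy-2,6,11-trimethyldodeca-2,4,6,8,10-pentaenoate
Conditions: NaBH4, EtOH, 0 °C
Reagents that add atoms: none
Why: Borohydride should reduce the aldehyde in a 1,2 sense and leave the conjugated ester untouched.

Step 17
Reactants: 28 ethyl (2E,4E,6E,8E,10E)-12-hydroxy-2,6,11-trimethyldodeca-2,4,6,8,10-pentaenoate
Product: 29 [(2E,4E,6E,8E,10E)-12-ethoxy-2,7,11-trimethyl-12-oxododeca-2,4,6,8,10-pentaen-1-yl]triphenylphosphonium bromide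
Conditions: PPh3·HBr, MeOH, rt
Reagents that add atoms: triphenylphosphine hydrobromide, [Br-].[PH+](c1ccccc1)(c1ccccc1)c1ccccc1
Why: The polyenylic alcohol ionises under the mild acid and the delocalised cation should be captured by PPh3 at the terminal carbon, the usual entry to carotenoid Wittig salts, which keeps the pentaene conjugated with the ester.

Step 18
Reactants: 23 (2E)-3-[(2R,6R,7aR)-6-hydroxy-4,4,7a-trimethyl-2,4,5,6,7,7a-hexahydro-1-benzofuran-2-yl]but-2-enal; 29 [(2E,4E,6E,8E,10E)-12-ethoxy-2,7,11-trimethyl-12-oxododeca-2,4,6,8,10-pentaen-1-yl]triphenylphosphonium bromide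
Product: 31 ethyl (3R,5R,8R,all-E)-5,8-epoxy-3-hydroxy-5,8-dihydro-8′-apo-β-caroten-8′-oate, via phosphorus ylide 30 (not isolated)
Conditions: 29, NaN(SiMe3)2, THF, −78 °C; then 23, −78 °C → 0 °C; then n-heptane, 80 °C, dark
Reagents that add atoms: none
Why: Wittig olefination of the C11 enal by the weakly basic, ester-conjugated pentaenyl ylide should form C11=C12 without deprotonating C8 or disturbing the free C3 hydroxyl, and brief heating should convert the sterically hindered 11Z isomer into the all-E ester.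

Step 19
Reactants: 31 ethyl (3R,5R,8R,all-E)-5,8-epoxy-3-hydroxy-5,8-dihydro-8′-apo-β-caroten-8′-oate
Product: 32 (3R,5R,8R,all-E)-5,8-epoxy-5,8-dihydro-8′-apo-β-carotene-3,8′-diol
Conditions: i-Bu2AlH, CH2Cl2, −78 °C; then aq. KNaC4H4O6
Reagents that add atoms: none
Why: The aluminium hydride should reduce the conjugated ester in a 1,2 sense to the allylic alcohol without touching the polyene or the cyclic ether.

Step 20
Reactants: 32 (3R,5R,8R,all-E)-5,8-epoxy-5,8-dihydro-8′-apo-β-carotene-3,8′-diol
Product: 33 (3R,5R,8R,all-E)-5,8-epoxy-3-hydroxy-5,8-dihydro-8′-apo-β-caroten-8′-al (CNP0118413.1)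
Conditions: MnO2, CH2Cl2, rt, dark
Reagents that add atoms: none
Why: Activated MnO2 should oxidise only the polyenylic primary alcohol to the aldehyde under neutral conditions, leaving the saturated C3 hydroxyl and the acid-labile C8–O bond intact.

Compound list
1 | ketoisophorone (2,6,6-trimethylcyclohex-2-ene-1,4-dione) | CC1=CC(=O)CC(C)(C)C1=O | starting material
2 | (6R)-2,2,6-trimethylcyclohexane-1,4-dione | C[C@@H]1CC(=O)CC(C)(C)C1=O | intermediate
3 | (4R,6R)-4-hydroxy-2,2,6-trimethylcyclohexan-1-one | C[C@@H]1C[C@@H](O)CC(C)(C)C1=O | intermediate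
4 | (1S,5R)-3,3,5-trimethyl-4-oxocyclohexyl 4-nitrobenzoate | C[C@@H]1C[C@H](OC(=O)c2ccc(cc2)[N+](=O)[O-])CC(C)(C)C1=O | intermediate
5 | (1S)-4-[(tert-butyldimethylsilyl)oxy]-3,5,5-trimethylcyclohex-3-en-1-yl 4-nitrobenzoate | CC1=C(O[Si](C)(C)C(C)(C)C)C(C)(C)C[C@@H](OC(=O)c2ccc(cc2)[N+](=O)[O-])C1 | intermediate
6 | (1S)-4-[(tert-butyldimethylsilyl)oxy]-3,5,5-trimethylcyclohex-3-en-1-ol | CC1=C(O[Si](C)(C)C(C)(C)C)C(C)(C)C[C@@H](O)C1 | intermediate
7 | 1-[(tert-butyldimethylsilyl)oxy]-2,2,6-trimethyl-7-oxabicyclo[4.1.0]heptan-4-ol, epoxide oxygen cis to the hydroxyl | CC(C)(C)[Si](C)(C)O[C@@]12O[C@]1(C)C[C@H](O)CC2(C)C | intermediate (not isolated)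
8 | (2R,4R)-2-[(tert-butyldimethylsilyl)oxy]-4-hydroxy-2,6,6-trimethylcyclohexan-1-one | O=C1C(C)(C)C[C@@H](O)C[C@@]1(C)O[Si](C)(C)C(C)(C)C | intermediate (not isolated)
9 | (2R,4R)-2,4-dihydroxy-2,6,6-trimethylcyclohexan-1-one | O=C1C(C)(C)C[C@@H](O)C[C@@]1(C)O | intermediate
10 | (2R,4R)-4-[(tert-butyldiphenylsilyl)oxy]-2-hydroxy-2,6,6-trimethylcyclohexan-1-one | O=C1C(C)(C)C[C@@H](O[Si](c2ccccc2)(c2ccccc2)C(C)(C)C)C[C@@]1(C)O | intermediate
11 | prenol (3-methylbut-2-en-1-ol) | CC(C)=CCO | starting material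
12 | tert-butyldimethyl[(3-methylbut-2-en-1-yl)oxy]silane | CC(C)=CCO[Si](C)(C)C(C)(C)C | intermediate
13 | (2E)-4-[(tert-butyldimethylsilyl)oxy]-2-methylbut-2-en-1-ol | OC/C(C)=C/CO[Si](C)(C)C(C)(C)C | intermediate
14 | {[(2E)-4-bromo-3-methylbut-2-en-1-yl]oxy}(tert-butyl)dimethylsilane | BrC/C(C)=C/CO[Si](C)(C)C(C)(C)C | intermediate
15 | potassium alkoxide of 10 | O=C1C(C)(C)C[C@@H](O[Si](c2ccccc2)(c2ccccc2)C(C)(C)C)C[C@@]1(C)[O-].[K+] | intermediate (not isolated)
16 | (2R,4R)-2-{[(2E)-4-[(tert-butyldimethylsilyl)oxy]-2-methylbut-2-en-1-yl]oxy}-4-[(tert-butyldiphenylsilyl)oxy]-2,6,6-trimethylcyclohexan-1-one (key-step precursor) | O=C1C(C)(C)C[C@@H](O[Si](c2ccccc2)(c2ccccc2)C(C)(C)C)C[C@@]1(C)OC/C(C)=C/CO[Si](C)(C)C(C)(C)C | intermediate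
17 | trimethylsilyldiazomethane | C[Si](C)(C)C=[N+]=[N-] | starting material
18 | lithium (trimethylsilyl)diazomethanide | [Li]C(=[N+]=[N-])[Si](C)(C)C | intermediate (not isolated)
19 | diazoalkene: 16 with the C6 carbonyl oxygen replaced by =C7=N2 | [N-]=[N+]=C=C1C(C)(C)C[C@@H](O[Si](c2ccccc2)(c2ccccc2)C(C)(C)C)C[C@@]1(C)OC/C(C)=C/CO[Si](C)(C)C(C)(C)C | intermediate (not isolated)
20 | alkylidene carbene: 16 with the C6 carbonyl oxygen replaced by the divalent carbon C7 | [C]=C1C(C)(C)C[C@@H](O[Si](c2ccccc2)(c2ccccc2)C(C)(C)C)C[C@@]1(C)OC/C(C)=C/CO[Si](C)(C)C(C)(C)C | intermediate (not isolated)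
21 | tert-butyl({(2E)-3-[(2R,6R,7aR)-6-[(tert-butyldiphenylsilyl)oxy]-4,4,7a-trimethyl-2,4,5,6,7,7a-hexahydro-1-benzofuran-2-yl]but-2-en-1-yl}oxy)dimethylsilane, the (3R,5R,8R) C15 core | CC(C)(C)[Si](C)(C)OC/C=C(\C)[C@H]1C=C2C(C)(C)C[C@@H](O[Si](c3ccccc3)(c3ccccc3)C(C)(C)C)C[C@@]2(C)O1 | intermediate
22 | (2R,6R,7aR)-2-[(2E)-4-hydroxybut-2-en-2-yl]-4,4,7a-trimethyl-2,4,5,6,7,7a-hexahydro-1-benzofuran-6-ol | OC/C=C(\C)[C@H]1C=C2C(C)(C)C[C@@H](O)C[C@@]2(C)O1 | intermediate
23 | (2E)-3-[(2R,6R,7aR)-6-hydroxy-4,4,7a-trimethyl-2,4,5,6,7,7a-hexahydro-1-benzofuran-2-yl]but-2-enal | O=C/C=C(\C)[C@H]1C=C2C(C)(C)C[C@@H](O)C[C@@]2(C)O1 | intermediate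
24 | (2E,4E,6E)-2,7-dimethylocta-2,4,6-trienedial | C\C(C=O)=C/C=C/C=C(\C)C=O | starting material
25 | ethyl (2E)-4-(diethoxyphosphoryl)-2-methylbut-2-enoate | CCOC(=O)/C(C)=C/CP(=O)(OCC)OCC | starting material
26 | sodium salt of the C4 carbanion of 25 | CCOC(=O)/C(C)=C/[CH-]P(=O)(OCC)OCC.[Na+] | intermediate (not isolated)
27 | ethyl (2E,4E,6E,8E,10E)-2,6,11-trimethyl-12-oxododeca-2,4,6,8,10-pentaenoate | CCOC(=O)/C(C)=C/C=C/C(C)=C/C=C/C=C(\C)C=O | intermediate
28 | ethyl (2E,4E,6E,8E,10E)-12-hydroxy-2,6,11-trimethyldodeca-2,4,6,8,10-pentaenoate | CCOC(=O)/C(C)=C/C=C/C(C)=C/C=C/C=C(\C)CO | intermediate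
29 | [(2E,4E,6E,8E,10E)-12-ethoxy-2,7,11-trimethyl-12-oxododeca-2,4,6,8,10-pentaen-1-yl]triphenylphosphonium bromide | CCOC(=O)/C(C)=C/C=C/C(C)=C/C=C/C=C(\C)C[P+](c1ccccc1)(c1ccccc1)c1ccccc1.[Br-] | intermediate
30 | phosphorus ylide of 29 | CCOC(=O)/C(C)=C/C=C/C(C)=C/C=C/C=C(\C)C=P(c1ccccc1)(c1ccccc1)c1ccccc1 | intermediate (not isolated)
31 | ethyl (3R,5R,8R,all-E)-5,8-epoxy-3-hydroxy-5,8-dihydro-8′-apo-β-caroten-8′-oate | CCOC(=O)/C(C)=C/C=C/C(C)=C/C=C/C=C(C)/C=C/C=C(\C)[C@H]1C=C2C(C)(C)C[C@@H](O)C[C@@]2(C)O1 | intermediate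
32 | (3R,5R,8R,all-E)-5,8-epoxy-5,8-dihydro-8′-apo-β-carotene-3,8′-diol | OC/C(C)=C/C=C/C(C)=C/C=C/C=C(C)/C=C/C=C(\C)[C@H]1C=C2C(C)(C)C[C@@H](O)C[C@@]2(C)O1 | intermediate
33 | (3R,5R,8R,all-E)-5,8-epoxy-3-hydroxy-5,8-dihydro-8′-apo-β-caroten-8′-al (CNP0118413.1) | C\C(C=O)=C/C=C/C(C)=C/C=C/C=C(C)/C=C/C=C(\C)[C@H]1C=C2C(C)(C)C[C@@H](O)C[C@@]2(C)O1 | target

Total step count: 20. Longest linear sequence: 14 steps (steps 1–7, 11–14 and 18–20).

Steps most likely to fail

Step 12. The lithiated diazomethane may fail to add to the C6 carbonyl, which lies between two fully substituted carbons, so that ketone would be returned. Once the carbene forms, it may discriminate poorly between the two C8 hydrogens or add to the C9=C10 bond. The fallback avoids the carbene and sets out from 10, returning at 21. (2E)-3-Methylpent-2-en-4-yn-1-ol (C#C/C(C)=C/CO, purchasable) is silylated with t-BuMe2SiCl and imidazole to tert-butyldimethyl{[(2E)-3-methylpent-2-en-4-yn-1-yl]oxy}silane F1. Its acetylide, generated with n-BuLi in THF at −78 °C and used in excess because the C5 hydroxyl of 10 is deprotonated first, adds to the C6 carbonyl of 10 to give the alkynyl diol F2 (the new C6 centre is of no consequence). Reduction with NaAlH2(OCH2CH2OMe)2 turns the propargylic alcohol into the (7E)-dienyl diol F3. A catalytic amount of pyridinium p-toluenesulfonate in CH2Cl2 at 0 °C ionises the doubly allylic tertiary C6 hydroxyl, and the C5 hydroxyl closes onto C8 with shift of the double bond to C6=C7. This should give 21 together with its C8 epimer F4, which is removed by chromatography.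

Step 11. The hindered tertiary potassium alkoxide may be alkylated too slowly, and the basic medium may cause silyl migration from O3 to O5 or an α-ketol rearrangement. The fallback alkylates the neutral alcohol under acid catalysis; it sets out from 13 and 10 and returns at 16. Alcohol 13 is treated with Cl3CCN and catalytic DBU to give (2E)-4-[(tert-butyldimethylsilyl)oxy]-2-methylbut-2-en-1-yl 2,2,2-trichloroacetimidate F5. This imidate should transfer its allyl group to the C5 hydroxyl of 10 under catalytic Me3SiOTf in CH2Cl2/cyclohexane at −20 °C.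

Step 6. The facial selectivity of the enol ether epoxidation may be poor or reversed, which would place the new oxygen trans to the C3 oxygen and give the wrong C5 configuration. The fallback turns an attack trans to the C3 oxygen to advantage and then resets C3 by oxidation and reduction; it sets out from 3 and returns at 9. Alcohol 3, which has the opposite C3 configuration, is bis-silylated with Me3SiOTf and Et3N to trimethyl{[(1R)-3,5,5-trimethyl-4-[(trimethylsilyl)oxy]cyclohex-3-en-1-yl]oxy}silane F6. Epoxidation with m-CPBA trans to the silyloxy group, followed by aqueous HCl, should give (2R,4S)-2,4-dihydroxy-2,6,6-trimethylcyclohexan-1-one F7, which already has the required tertiary centre. Dess–Martin periodinane oxidises the secondary alcohol to (2R)-2-hydroxy-2,6,6-trimethylcyclohexane-1,4-dione F8. LiBH(s-Bu)3 at −78 °C should then attack the C4 carbonyl from the equatorial side, away from the axial C2 hydroxyl and the axial C6 methyl, to give the cis diol 9.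

Further compounds
F1 | step 12 | tert-butyldimethyl{[(2E)-3-methylpent-2-en-4-yn-1-yl]oxy}silane | C#C/C(C)=C/CO[Si](C)(C)C(C)(C)C
F2 | step 12 | (2R,4R)-1-{(3E)-5-[(tert-butyldimethylsilyl)oxy]-3-methylpent-3-en-1-yn-1-yl}-4-[(tert-butyldiphenylsilyl)oxy]-2,6,6-trimethylcyclohexane-1,2-diol (C1 unassigned) | OC1(C#C/C(C)=C/CO[Si](C)(C)C(C)(C)C)C(C)(C)C[C@@H](O[Si](c2ccccc2)(c2ccccc2)C(C)(C)C)C[C@@]1(C)O
F3 | step 12 | (2R,4R)-1-{(1E,3E)-5-[(tert-butyldimethylsilyl)oxy]-3-methylpenta-1,3-dien-1-yl}-4-[(tert-butyldiphenylsilyl)oxy]-2,6,6-trimethylcyclohexane-1,2-diol (C1 unassigned) | OC1(/C=C/C(C)=C/CO[Si](C)(C)C(C)(C)C)C(C)(C)C[C@@H](O[Si](c2ccccc2)(c2ccccc2)C(C)(C)C)C[C@@]1(C)O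
F4 | step 12 | C8 epimer of 21, (2S,6R,7aR) | CC(C)(C)[Si](C)(C)OC/C=C(\C)[C@@H]1C=C2C(C)(C)C[C@@H](O[Si](c3ccccc3)(c3ccccc3)C(C)(C)C)C[C@@]2(C)O1
F5 | step 11 | (2E)-4-[(tert-butyldimethylsilyl)oxy]-2-methylbut-2-en-1-yl 2,2,2-trichloroacetimidate | N=C(OC/C(C)=C/CO[Si](C)(C)C(C)(C)C)C(Cl)(Cl)Cl
F6 | step 6 | trimethyl{[(1R)-3,5,5-trimethyl-4-[(trimethylsilyl)oxy]cyclohex-3-en-1-yl]oxy}silane | CC1=C(O[Si](C)(C)C)C(C)(C)C[C@H](O[Si](C)(C)C)C1
F7 | step 6 | (2R,4S)-2,4-dihydroxy-2,6,6-trimethylcyclohexan-1-one | O=C1C(C)(C)C[C@H](O)C[C@@]1(C)O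
F8 | step 6 | (2R)-2-hydroxy-2,6,6-trimethylcyclohexane-1,4-dione | O=C1C(C)(C)CC(=O)C[C@@]1(C)O
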